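**Plan**

- Retrosynthetic cuts: the acid comes from its methyl ester. The diene is cut at C1'=C2' (Horner–Wadsworth–Emmons) into a (2R)-2-formyl-2-methylchroman and an E-allylic phosphonate. The formyl group is traced back to a vinyl group.
- The O1–C2 bond of the 2-methyl-2-vinylchroman is then cut and the oxygen is moved along the allyl unit to the vinyl terminus. This re-opens the six-membered pyran ring to an eight-membered (3Z)-4-methyl-5,6-dihydro-2H-1-benzoxocine, which is cut at its alkene (ring-closing metathesis), at O–allyl and at aryl–CH2.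
- Enabling feature: C2 of the pyran ring is tertiary, allylic (C2–C1'=C2') and bound to O1, an aryl oxygen para to the C6 carboxyl group. Such an aryloxide can both leave from and add to a π-allylpalladium unit, so the pyran ring and the benzoxocine ring are two closures of one allyl complex.
- Forward order: Negishi coupling and O-allylation of methyl 4-hydroxy-3-iodobenzoate, metathesis to the eight-membered ring (only Z is possible), Pd-catalysed contraction to the chroman, ozonolysis, olefination with the side chain (three steps from dihydro-β-ionone), saponification.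
- Stereochemistry: the only stereocentre (C2, R) is set in the ring contraction by a chiral bisphosphine ligand from an achiral precursor, through equilibrating diastereomeric allyl complexes that funnel into one configuration. The 3'E alkene comes from syn-carboalumination and the 1'E alkene from the olefination.

Key step: step 4

Assumption: by analogy with acyclic Z-configured phenol allyl carbonates, the (S,S)-ligand is taken to give the (R)-vinylchroman; the configuration would be checked by correlation, and if the sense is opposite the (R,R)-ligand is used with no other change.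

Remark: conjugate bases (phenoxide, enolate, acetylide, lithiated phosphonate) and catalyst-bound species are not numbered.

**Step 1**
Reactants: 1 methyl 4-hydroxy-3-iodobenzoate; 2 4-bromo-2-methylbut-1-ene
Product: 4 methyl 4-hydroxy-3-(3-methylbut-3-en-1-yl)benzoate, via alkylzinc bromide 3 (not isolated)
Conditions: 2, Zn dust (activated), LiCl, THF, 50 °C; then slow addition to 1, Pd(OAc)2 (1 mol%), SPhos (2 mol%), THF, 25 °C
Reagents that add atoms: zinc, [Zn] (retained only in intermediate 3)
Why: Negishi sp2–sp3 coupling, in which the alkylzinc from LiCl-assisted zinc insertion tolerates the ester and, on slow addition to a fast Pd/SPhos catalyst, the phenol O–H, and the primary homoallyl group should transfer without isomerisation.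

**Step 2**
Reactants: 4 methyl 4-hydroxy-3-(3-methylbut-3-en-1-yl)benzoate; 5 allyl bromide
Product: 6 methyl 4-(allyloxy)-3-(3-methylbut-3-en-1-yl)benzoate
Conditions: K2CO3, DMF, 25 °C
Reagents that add atoms: none
Why: Williamson ether synthesis, in which the acidic p-acylphenol is deprotonated by K2CO3 and O-alkylated by SN2 at the primary allylic bromide.

**Step 3**
Reactants: 6 methyl 4-(allyloxy)-3-(3-methylbut-3-en-1-yl)benzoate
Product: 7 methyl (3Z)-4-methyl-5,6-dihydro-2H-1-benzoxocine-8-carboxylate
Conditions: (H2IMes)(PCy3)Cl2Ru=CHPh (5 mol%), 1,4-benzoquinone (10 mol%), toluene (2 mM), 80 °C, Ar sparge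
Reagents that add atoms: none
Why: Ring-closing metathesis, in which the catalyst loads on the monosubstituted allyl ether and closes on the 1,1-disubstituted alkene under high dilution, the benzo fusion eases closure, and an eight-membered ring can hold only the Z alkene, so the geometry needed in step 4 is fixed without a stereoselective olefination.

**Step 4**
Reactants: 7 methyl (3Z)-4-methyl-5,6-dihydro-2H-1-benzoxocine-8-carboxylate
Product: 8 methyl (2R)-2-ethenyl-2-methyl-3,4-dihydro-2H-chromene-6-carboxylate
Conditions: Pd2(dba)3·CHCl3 (2.5 mol%), (S,S)-DACH-phenyl ligand [N,N'-((1S,2S)-cyclohexane-1,2-diyl)bis(2-(diphenylphosphino)benzamide)] (7.5 mol%), AcOH (1 equiv), CH2Cl2, 25 °C, stopped at full conversion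
Reagents that add atoms: none
Why: Proposed new method: Pd(0)–ligand binds the strained ring alkene C3=C4 of 7 anti to the allylic C2–O1 bond and ionises it, the aryloxide being a competent leaving group because it lies para to the CO2Me group and is hydrogen-bonded by AcOH, which gives an η3-allylpalladium(II) unit (C2–C3–C4) that carries the phenol on an arm held anti by the former Z geometry. The two complexes that differ in the allyl face bound to Pd interconvert by η3–η1–η3 slippage at the unsubstituted terminus C2 faster than either closes, and the oxygen then attacks the substituted terminus C4 anti to Pd, so that C2 and C3 leave the ring and become the vinyl group (net 1,3-shift of oxygen, eight-membered to six-membered ring). The closest known reaction type is the intramolecular Pd-catalysed asymmetric allylic alkylation of phenols bearing an acyclic trisubstituted allyl carbonate, together with the Pd(0)-catalysed equilibration of branched and linear allyl aryl ethers; what has not been shown is a ring aryl ether as the leaving group and the use of the event as an enantioselective ring contraction. The pyran ring closes in the 6-exo-trig mode on the allyl terminus, whereas the competing 8-endo closure only returns 7, so that release of medium-ring strain should carry the equilibrium to 8. The new quaternary centre C2 of 8 is controlled by the chiral pocket of the ligand alone (catalyst control under Curtin–Hammett conditions), since 7 has no stereocentre. The step needs branched regioselectivity, which the ring sizes secure, a single allyl geometry, which the ring-enforced Z alkene secures, and a product that re-ionises more slowly than 7, which the loss of strain and the crowded tertiary C–O bond of 8 should secure if the run is stopped at full conversion.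

**Step 5**
Reactants: 8 methyl (2R)-2-ethenyl-2-methyl-3,4-dihydro-2H-chromene-6-carboxylate
Product: 10 methyl (2R)-2-formyl-2-methyl-3,4-dihydro-2H-chromene-6-carboxylate, via secondary ozonide 9 (not isolated)
Conditions: O3, CH2Cl2, −78 °C; then Me2S, −78 °C → rt
Reagents that add atoms: ozone, [O-][O+]=O
Why: Ozonolysis with reductive work-up cleaves the only C=C bond, and C2, which bears no hydrogen, cannot epimerise.

**Step 6**
Reactants: 11 dihydro-β-ionone [4-(2,6,6-trimethylcyclohex-1-en-1-yl)butan-2-one]
Product: 13 2-(but-3-yn-1-yl)-1,3,3-trimethylcyclohex-1-ene, via enol phosphate 12 (not isolated)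
Conditions: LDA (commercial solution, 1.05 equiv), THF, −78 °C; ClP(O)(OEt)2, −78 °C → rt; LDA (2.3 equiv), −78 °C → rt; H2O
Reagents that add atoms: diethyl chlorophosphate, CCOP(=O)(Cl)OCC (retained only in intermediate 12)
Why: Methyl ketone to terminal alkyne conversion, in which kinetic deprotonation on the CH3 side, O-phosphorylation and LDA-induced E2 loss of diethyl phosphate give the acetylide, which is protonated on work-up.

**Step 7**
Reactants: 13 2-(but-3-yn-1-yl)-1,3,3-trimethylcyclohex-1-ene
Product: 16 (2E)-3-methyl-5-(2,6,6-trimethylcyclohex-1-en-1-yl)pent-2-en-1-ol, via alkenylalane 14 (not isolated), via lithium alanate 15 (not isolated)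
Conditions: Me3Al, Cp2ZrCl2 (20 mol%), CH2Cl2, 0 °C → rt; volatiles removed; n-BuLi, hexane/THF, 0 °C; (CH2O)n, rt; aq. Rochelle salt
Reagents that add atoms: trimethylaluminium, C[Al](C)C; n-butyllithium, [Li]CCCC (retained only in intermediate 15); paraformaldehyde (as formaldehyde), C=O
Why: Zr-catalysed carboalumination adds Me and Al syn with Al on the terminal carbon, which fixes the E geometry, and the derived alanate is hydroxymethylated by formaldehyde with retention.

**Step 8**
Reactants: 16 (2E)-3-methyl-5-(2,6,6-trimethylcyclohex-1-en-1-yl)pent-2-en-1-ol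
Product: 17 diethyl [(2E)-3-methyl-5-(2,6,6-trimethylcyclohex-1-en-1-yl)pent-2-en-1-yl]phosphonate
Conditions: P(OEt)3 (3 equiv), ZnI2 (1.5 equiv), THF, reflux
Reagents that add atoms: triethyl phosphite, CCOP(OCC)OCC
Why: Zinc iodide-mediated one-flask Michaelis–Arbuzov-type conversion of a primary allylic alcohol, in which transesterification to the allyl diethyl phosphite and zinc-assisted O-to-P transfer at the primary carbon should give the phosphonate without allylic transposition or loss of alkene geometry.

**Step 9**
Reactants: 10 methyl (2R)-2-formyl-2-methyl-3,4-dihydro-2H-chromene-6-carboxylate; 17 diethyl [(2E)-3-methyl-5-(2,6,6-trimethylcyclohex-1-en-1-yl)pent-2-en-1-yl]phosphonate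
Product: 18 methyl (2R)-2-methyl-2-[(1E,3E)-4-methyl-6-(2,6,6-trimethylcyclohex-1-en-1-yl)hexa-1,3-dien-1-yl]-3,4-dihydro-2H-chromene-6-carboxylate
Conditions: 17, n-BuLi, THF/DMPU, −78 °C; then 10, −78 °C → rt
Reagents that add atoms: none
Why: Horner–Wadsworth–Emmons olefination, in which the lithiated allylic phosphonate adds through its α-carbon to the non-enolisable aldehyde far faster than to the aryl ester, and reversible addition with elimination of the less crowded adduct should give the new E alkene while C2 is untouched.

**Step 10**
Reactants: 18 methyl (2R)-2-methyl-2-[(1E,3E)-4-methyl-6-(2,6,6-trimethylcyclohex-1-en-1-yl)hexa-1,3-dien-1-yl]-3,4-dihydro-2H-chromene-6-carboxylate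
Product: 19 (2R)-2-methyl-2-[(1E,3E)-4-methyl-6-(2,6,6-trimethylcyclohex-1-en-1-yl)hexa-1,3-dien-1-yl]-3,4-dihydro-2H-chromene-6-carboxylic acid (CNP0265961.1)
Conditions: LiOH, THF/MeOH/H2O, 40 °C; then cold 0.5 M HCl to pH 4
Reagents that add atoms: lithium hydroxide, [Li+].[OH-]
Why: Saponification (BAc2) leaves the diene and the ether untouched, and the mild cold acidification avoids ionisation of the tertiary dienylic aryl ether.

**Compound list**

1 | methyl 4-hydroxy-3-iodobenzoate | COC(=O)c1ccc(O)c(I)c1 | starting material
2 | 4-bromo-2-methylbut-1-ene | CC(=C)CCBr | starting material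
3 | (3-methylbut-3-en-1-yl)zinc bromide | CC(=C)CC[Zn]Br | intermediate
4 | methyl 4-hydroxy-3-(3-methylbut-3-en-1-yl)benzoate | COC(=O)c1ccc(O)c(CCC(C)=C)c1 | intermediate
5 | allyl bromide | C=CCBr | starting material
6 | methyl 4-(allyloxy)-3-(3-methylbut-3-en-1-yl)benzoate | COC(=O)c1ccc(OCC=C)c(CCC(C)=C)c1 | intermediate
7 | methyl (3Z)-4-methyl-5,6-dihydro-2H-1-benzoxocine-8-carboxylate | COC(=O)c1ccc2OC/C=C(C)\CCc2c1 | intermediate
8 | methyl (2R)-2-ethenyl-2-methyl-3,4-dihydro-2H-chromene-6-carboxylate | C=C[C@@]1(C)CCc2cc(C(=O)OC)ccc2O1 | intermediate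
9 | methyl (2R)-2-methyl-2-(1,2,4-trioxolan-3-yl)-3,4-dihydro-2H-chromene-6-carboxylate (epimers at the trioxolane carbon) | O1COOC1[C@@]2(C)CCc3cc(C(=O)OC)ccc3O2 | intermediate
10 | methyl (2R)-2-formyl-2-methyl-3,4-dihydro-2H-chromene-6-carboxylate | O=C[C@@]1(C)CCc2cc(C(=O)OC)ccc2O1 | intermediate
11 | dihydro-β-ionone, 4-(2,6,6-trimethylcyclohex-1-en-1-yl)butan-2-one | CC(=O)CCC1=C(C)CCCC1(C)C | starting material
12 | diethyl 4-(2,6,6-trimethylcyclohex-1-en-1-yl)but-1-en-2-yl phosphate | C=C(CCC1=C(C)CCCC1(C)C)OP(=O)(OCC)OCC | intermediate
13 | 2-(but-3-yn-1-yl)-1,3,3-trimethylcyclohex-1-ene | C#CCCC1=C(C)CCCC1(C)C | intermediate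
14 | dimethyl[(1E)-2-methyl-4-(2,6,6-trimethylcyclohex-1-en-1-yl)but-1-en-1-yl]alane | C[Al](C)/C=C(C)/CCC1=C(C)CCCC1(C)C | intermediate
15 | lithium butyl(dimethyl)[(1E)-2-methyl-4-(2,6,6-trimethylcyclohex-1-en-1-yl)but-1-en-1-yl]alanate | [Li+].CCCC[Al-](C)(C)/C=C(C)/CCC1=C(C)CCCC1(C)C | intermediate
16 | (2E)-3-methyl-5-(2,6,6-trimethylcyclohex-1-en-1-yl)pent-2-en-1-ol | OC/C=C(C)/CCC1=C(C)CCCC1(C)C | intermediate
17 | diethyl [(2E)-3-methyl-5-(2,6,6-trimethylcyclohex-1-en-1-yl)pent-2-en-1-yl]phosphonate | CCOP(=O)(OCC)C/C=C(C)/CCC1=C(C)CCCC1(C)C | intermediate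
18 | methyl ester of the target, (2R,1'E,3'E) | CC1=C(CC/C(C)=C/C=C/[C@@]2(C)CCc3cc(C(=O)OC)ccc3O2)C(C)(C)CCC1 | intermediate
19 | (2R)-2-methyl-2-[(1E,3E)-4-methyl-6-(2,6,6-trimethylcyclohex-1-en-1-yl)hexa-1,3-dien-1-yl]-3,4-dihydro-2H-chromene-6-carboxylic acid | CC1=C(CC/C(C)=C/C=C/[C@@]2(C)CCc3cc(C(=O)O)ccc3O2)C(C)(C)CCC1 | target

**Totals**

Total step count: 10.
Longest linear sequence: 7 (steps 1, 2, 3, 4, 5, 9, 10).

**Steps most likely to fail**

**Step 4.**
- What may go wrong: ionisation of a primary aryl ether at a trisubstituted alkene may be too slow.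
- The product may re-ionise and lose enantiopurity with time.
- The allyl complex may lose a β-hydrogen to give an open-chain diene.
- Fallback (known chemistry only): it sets out from 4 and comes back at 10, bypassing steps 2 to 5. Prilezhaev epoxidation of 4 (m-CPBA, NaHCO3, CH2Cl2) gives racemic methyl 4-hydroxy-3-[2-(2-methyloxiran-2-yl)ethyl]benzoate F1. Catalytic camphorsulfonic acid then induces 6-exo opening of the epoxide at its tertiary carbon by the phenol, giving racemic methyl 2-(hydroxymethyl)-2-methylchroman-6-carboxylate F2. Steglich esterification with (S)-O-methylmandelic acid gives the (2R)-chromanylmethyl (S)-O-methylmandelate F3 and the (2S)-chromanylmethyl (S)-O-methylmandelate F4, which are separated by crystallisation or chromatography. Transesterification of F3 (K2CO3, MeOH, in which the aryl methyl ester exchanges only with itself) frees methyl (2R)-2-(hydroxymethyl)-2-methylchroman-6-carboxylate F5. Dess–Martin oxidation of F5 gives 10.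

**Step 3.**
- What may go wrong: closure of the eight-membered ring on the 1,1-disubstituted alkene may be slower than intermolecular metathesis (oligomerisation).
- Ruthenium hydrides may shift the allyl ether to a propenyl ether, with loss of a ring carbon.
- Fallback: it sets out from 1 and comes back at 7, and it closes the ring at the O1–C2 bond instead of at the alkene. Suzuki–Miyaura vinylation of 1 (potassium vinyltrifluoroborate, PdCl2(dppf), Et3N, n-PrOH) gives methyl 4-hydroxy-3-vinylbenzoate F6. Hydroboration with 9-BBN gives the B-alkyl borane methyl 3-[2-(9-borabicyclo[3.3.1]nonan-9-yl)ethyl]-4-hydroxybenzoate F7. This is coupled in the same flask (B-alkyl Suzuki–Miyaura, PdCl2(dppf), K3PO4, DMF/H2O) with (Z)-3-iodobut-2-en-1-ol, with retention of geometry, to methyl 4-hydroxy-3-[(3Z)-5-hydroxy-3-methylpent-3-en-1-yl]benzoate F8. An intramolecular Mitsunobu reaction (PPh3, DIAD, toluene, slow addition at high dilution) closes the ether to 7.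

**Step 9.**
- What may go wrong: addition to the neopentyl-type aldehyde may be sluggish and elimination of the adduct incomplete.
- Attack may occur through the γ-carbon of the phosphonate anion.
- Geometric integrity may be lost through the delocalised anion.
- Fallback: it sets out from 10 (with alane 14 taken from step 7) and comes back at 18, and it forms the C2'–C3' single bond instead of the C1'=C2' double bond. Takai olefination of 10 (CrCl2, CHI3, THF, 0 °C) gives methyl (2R)-2-[(E)-2-iodoethenyl]-2-methylchroman-6-carboxylate F9. A Negishi alkenyl–alkenyl coupling of F9 with 14 (Pd(PPh3)4, ZnCl2, THF, rt, short contact time) joins two alkenes of fixed geometry to give 18.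

**Further compounds**

F1 | step 4 | methyl 4-hydroxy-3-[2-(2-methyloxiran-2-yl)ethyl]benzoate (racemic) | COC(=O)c1ccc(O)c(CCC2(C)CO2)c1
F2 | step 4 | methyl 2-(hydroxymethyl)-2-methylchroman-6-carboxylate (racemic) | COC(=O)c1ccc2OC(C)(CO)CCc2c1
F3 | step 4 | (2R)-chromanylmethyl (S)-O-methylmandelate | CO[C@H](C(=O)OC[C@@]1(C)CCc2cc(C(=O)OC)ccc2O1)c1ccccc1
F4 | step 4 | (2S)-chromanylmethyl (S)-O-methylmandelate | CO[C@H](C(=O)OC[C@]1(C)CCc2cc(C(=O)OC)ccc2O1)c1ccccc1
F5 | step 4 | methyl (2R)-2-(hydroxymethyl)-2-methylchroman-6-carboxylate | OC[C@@]1(C)CCc2cc(C(=O)OC)ccc2O1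
F6 | step 3 | methyl 4-hydroxy-3-vinylbenzoate | C=Cc1cc(C(=O)OC)ccc1O
F7 | step 3 | methyl 3-[2-(9-borabicyclo[3.3.1]nonan-9-yl)ethyl]-4-hydroxybenzoate | COC(=O)c1ccc(O)c(CCB2C3CCCC2CCC3)c1
F8 | step 3 | methyl 4-hydroxy-3-[(3Z)-5-hydroxy-3-methylpent-3-en-1-yl]benzoate | COC(=O)c1ccc(O)c(CC/C(C)=C\CO)c1
F9 | step 9 | methyl (2R)-2-[(E)-2-iodoethenyl]-2-methylchroman-6-carboxylate | I/C=C/[C@@]1(C)CCc2cc(C(=O)OC)ccc2O1
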